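## Structural features

The target is a flavonol: a 4H-chromen-4-one in which a benzo ring (ring A, C4a to C8a) is fused to a pyranone (ring C, O1 to C4), with an aryl group (ring B) on C2 and a hydroxyl on C3. Ring A carries hydroxyls on C6 and C7 and hydrogens on C5 and C8. Together with O1 on C8a it is therefore a 1,2,4-trioxygenated benzene, with O1 para to the C6 hydroxyl and the C4 carbonyl attached at C4a. Ring B is a differentiated catechol: a prenyl (3-methylbut-2-en-1-yl) ether on O3' and a free hydroxyl on C4'. There is no stereocentre, chain or macrocycle; the problem is the ordering of six oxygen functions on a small skeleton. The aryl prenyl ether is the fragile group. It does not survive protic or Lewis acid, hydrogenolysis or electrophilic oxidants, which excludes benzyl, methyl and acetal protecting groups and a late hydroxylation of C3 with a dioxirane or peracid. The free catechol and the 3-hydroxy-4-ketone are also air-sensitive in base. The real difficulty is to build the trioxygenated ring A and the C3-oxygenated ring C without having to tell three ring A oxygens apart, and to finish with deprotections that spare the prenyl ether. The key step exploits the para relationship between O1 (on C8a) and the C6 hydroxyl, next to the C7 hydroxyl. This is the pattern left when an oxygen nucleophile adds to the ortho-quinone of a 4-acylcatechol, so the O1–C8a bond can be made oxidatively on a ring A that owns only its two catechol oxygens.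

## Logic of the disconnections

14 to 13. The bond cut is the ester bond between O3 and an acetyl carbon. O3 has to be acylated while ring C is closed oxidatively, because a free hydroxyl between the two carbonyls would make the precursor a reductone. The gain is small, but it leaves a last step that is a neutral transesterification. The demand is a method that is neither acidic (prenyl ether) nor basic enough to expose the catechol to air oxidation.

13 to 11, through 12. The bond cut is O1–C8a. Ring C is opened and ring A falls back to a plain catechol with hydrogen on the future C8a. The bicyclic core becomes two benzene rings joined by a three-carbon 1,3-dicarbonyl chain, and ring A no longer needs a third oxygen. The forward step must oxidize only the ring A catechol, to 12. The enol oxygen on the future C2 must then add to the ring carbon ortho to the side chain and para to the C6 oxygen, and the catechol must be restored.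

11 to 10. The bonds cut are three O–Si bonds (O6, O7, O4'). The phenols have to be masked during the base-mediated steps, and ring A must be free for the oxidation. Silyl ethers are chosen because fluoride leaves the prenyl ether alone. The demand is a fluoride source mild enough not to remove or shift the acetyl group or cleave the dione.

10 to 9. The bond cut is the O3–acetyl bond. The forward step must acylate the carbinol oxygen and not an enol oxygen.

9 to 8. The bond cut is C2–C3, and the O3–C2 ester bond is restored: an O-to-C 1,2-acyl shift read backwards. The carbon–carbon bond between the two halves is traced to an ester linkage, and the oxygen on C3 is present from the start, so C3 is never oxidized. The demand is enolate formation that leaves aryl silyl ethers intact, and an intramolecular shift that is faster than intermolecular acyl transfer.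

8 to 5 and 7. The bond cut is O3–C3, the alkyl–oxygen bond of the ester. The route becomes convergent: a ring B acid and a ring A alpha-chloro ketone. The demand is a carboxylate alkylation under conditions too mild to desilylate.

7 to 6. The bonds cut are two O–Si bonds. 6 is commercial and already holds ring A, C4, C3 and the leaving group on C3. The demand is silylation without displacement of the alpha-chloride.

5 to 4. The carboxyl C–O bond is removed (acid to aldehyde). The demand is an oxidant that spares the prenyl alkene.

4 to 3. The bond cut is O4'–Si. The demand is trivial.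

3 to 1 and 2. The bond cut is O3'–CH2 of the prenyl ether. Both are commercial. The demand is alkylation of the less acidic oxygen meta to the aldehyde in the presence of the more acidic para one.

## Other disconnections considered

Alternative 1: the Algar–Flynn–Oyamada route, the first that comes to mind. The cut is O1–C2 and the C3–O bond, with C2–C3 traced to an aldol condensation. A ring A acetophenone that already carries O1 is condensed with a ring B aldehyde to the 2'-hydroxychalcone A1, and alkaline H2O2 closes ring C and hydroxylates C3 to give the protected flavonol A2. The ground for preferring the chosen plan is structural. The acetophenone needs three ring A oxygens, one of them differentiated. Its protecting groups must survive hot hydroxide and alkaline peroxide, which excludes esters and silyl ethers. They must then leave without acid, Lewis acid or hydrogen, which excludes the methoxymethyl groups of A2 as well as benzyl and methyl ethers, since aryl prenyl ethers ionize under acid. The chosen plan needs no oxygen on C8a in any starting material and uses only fluoride-labile and transesterifiable groups. The step counts are similar.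

Alternative 2: ring A built from open-chain carbons by a Diels–Alder reaction. The cut is C4a–C5 and C8–C8a. The 2-aryl-3-acetoxy-4-pyranone A3 would act as dienophile at its unsubstituted C=C bond towards the 2,3-bis(silyloxy)diene A4, and the cis-fused adduct A5 would be dehydrogenated to the catechol. The grounds against it are mechanistic. That C=C bond is part of a vinylogous ester with aromatic character and is a poor partner for an electron-rich diene. An activating group on the carbon that becomes C4a would be needed and would have to be expelled later. The aromatization requires removal of four hydrogens with a quinone oxidant of the kind that also cleaves prenyl ethers. A3 itself would need a synthesis about as long as that of a flavone, so the plan would be longer.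

Alternative 3: carbonylative alkyne annulation. The cut is O1–C2 and the two bonds to C4. An ortho-iodophenol, CO and an arylacetylene (PdCl2(PPh3)2, CuI) would give ynone A6, and 6-endo-dig addition of the phenol would give flavone A7. The C3 hydroxyl would then be introduced last. The ground against it is chemoselectivity. An electrophilic oxidant for the electron-poor C2=C3 bond would attack the electron-rich trisubstituted prenyl alkene first. If the prenyl group were added after the hydroxylation, O3' would have to be alkylated selectively among five hydroxyls. The iodophenol again needs three differentiated ring A oxygens, and 5-exo closure to an aurone competes with the 6-endo mode.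

Key step: step 9

Assumptions and conventions: the target has no stereocentre; 9, 10, 11 and 12 are racemic at C2 and this centre is erased in step 9. Atoms of open-chain intermediates carry the locants they have in the flavonol (O1, C2 to C4, C4a to C8a, C1' to C6'). Phenoxides and enolates formed by deprotonation are treated as forms of the numbered compound. TBS = tert-butyldimethylsilyl; prenyl = 3-methylbut-2-en-1-yl.

## Steps

Step 1
Reactants: 1 3,4-dihydroxybenzaldehyde; 2 prenyl bromide (1-bromo-3-methylbut-2-ene)
Product: 3 4-hydroxy-3-(prenyloxy)benzaldehyde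
Conditions: NaH (2.2 equiv), DMSO, 20 °C; then 2 (1.0 equiv), 20 °C; aq. HCl work-up
Reagents that add atoms: none
Why: Williamson ether synthesis on the dianion: the O4 phenoxide is delocalized into the para aldehyde and is the weaker nucleophile, so one equivalent of the allylic bromide should react at the localized O3 phenoxide. Limiting 2 to one equivalent should prevent dialkylation.

Step 2
Reactants: 3 4-hydroxy-3-(prenyloxy)benzaldehyde
Product: 4 3-(prenyloxy)-4-(TBS-oxy)benzaldehyde
Conditions: TBSCl, imidazole, DMF, rt
Reagents that add atoms: tert-butyldimethylsilyl chloride, CC(C)(C)[Si](C)(C)Cl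
Why: Standard silylation of the only free phenol. The silyl ether should survive the amide base of step 6 and leave later with fluoride, which does not touch the prenyl ether.

Step 3
Reactants: 4 3-(prenyloxy)-4-(TBS-oxy)benzaldehyde
Product: 5 3-(prenyloxy)-4-(TBS-oxy)benzoic acid
Conditions: NaClO2, NaH2PO4, 2-methylbut-2-ene (20 equiv), t-BuOH/H2O, 0 °C to rt
Reagents that add atoms: sodium chlorite, [Na+].[O-]Cl=O
Why: Pinnick oxidation of an aryl aldehyde. The large excess of scavenger alkene should intercept the hypochlorous acid before it reaches the prenyl alkene or the electron-rich ring, and the aryl silyl ether should be stable at the buffer pH.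

Step 4
Reactants: 6 2-chloro-1-(3,4-dihydroxyphenyl)ethan-1-one
Product: 7 1-[3,4-bis(TBS-oxy)phenyl]-2-chloroethan-1-one
Conditions: TBSOTf (2.2 equiv), 2,6-lutidine, CH2Cl2, -78 to 0 °C
Reagents that add atoms: tert-butyldimethylsilyl trifluoromethanesulfonate, CC(C)(C)[Si](C)(C)OS(=O)(=O)C(F)(F)F
Why: Silylation of both catechol hydroxyls with a silyl triflate. The hindered pyridine base is not nucleophilic enough to displace the alpha-chloride and too weak to form the silyl enol ether at this temperature.

Step 5
Reactants: 5 3-(prenyloxy)-4-(TBS-oxy)benzoic acid; 7 1-[3,4-bis(TBS-oxy)phenyl]-2-chloroethan-1-one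
Product: 8 2-[3,4-bis(TBS-oxy)phenyl]-2-oxoethyl 3-(prenyloxy)-4-(TBS-oxy)benzoate
Conditions: iPr2NEt (1.2 equiv), DMF, 40 °C
Reagents that add atoms: none
Why: SN2 displacement of an alpha-halo ketone by a carboxylate (phenacyl ester formation). The adjacent carbonyl activates the chloride, and the hindered amine base should leave the aryl silyl ethers intact.

Step 6
Reactants: 8 2-[3,4-bis(TBS-oxy)phenyl]-2-oxoethyl 3-(prenyloxy)-4-(TBS-oxy)benzoate
Product: 9 rac-1-[3,4-bis(TBS-oxy)phenyl]-2-hydroxy-3-[3-(prenyloxy)-4-(TBS-oxy)phenyl]propane-1,3-dione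
Conditions: LiN(SiMe3)2 (2.2 equiv), THF, -78 to 0 °C, argon; then AcOH, -78 °C
Reagents that add atoms: none
Why: Base-induced O-to-C 1,2-acyl shift of an alpha-acyloxy ketone, the rearrangement of the phenacyl ester route to flavonols and a relative of the Baker–Venkataraman rearrangement: the enolate carbon C3 attacks the ester carbonyl and the three-membered tetrahedral intermediate collapses to the alkoxide of the 2-hydroxy-1,3-dione. The second equivalent of base should draw the equilibrium forward by forming the enediolate. The new C2 centre is racemic and is erased in step 9.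

Step 7
Reactants: 9 rac-1-[3,4-bis(TBS-oxy)phenyl]-2-hydroxy-3-[3-(prenyloxy)-4-(TBS-oxy)phenyl]propane-1,3-dione
Product: 10 rac-1-[3,4-bis(TBS-oxy)phenyl]-1,3-dioxo-3-[3-(prenyloxy)-4-(TBS-oxy)phenyl]propan-2-yl acetate
Conditions: Ac2O, pyridine, DMAP (cat.), CH2Cl2, 0 °C
Reagents that add atoms: acetic anhydride, CC(=O)OC(C)=O
Why: Nucleophile-catalysed acylation of a secondary alcohol. The 2-substituted 1,3-dione is little enolized, so the carbinol oxygen should react in preference to an enol oxygen. The acetyl group blocks the reductone behaviour that a free hydroxy-dione would show in step 9.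

Step 8
Reactants: 10 rac-1-[3,4-bis(TBS-oxy)phenyl]-1,3-dioxo-3-[3-(prenyloxy)-4-(TBS-oxy)phenyl]propan-2-yl acetate
Product: 11 rac-1-(3,4-dihydroxyphenyl)-3-[4-hydroxy-3-(prenyloxy)phenyl]-1,3-dioxopropan-2-yl acetate
Conditions: Et3N·3HF, THF, 0 °C to rt, argon
Reagents that add atoms: none
Why: Fluoride cleavage of aryl silyl ethers, which are the most labile silyl ethers because phenoxide is a good leaving group. The nearly neutral amine–HF complex should leave the acetate, the dione and the prenyl ether untouched.

Step 9
Reactants: 11 rac-1-(3,4-dihydroxyphenyl)-3-[4-hydroxy-3-(prenyloxy)phenyl]-1,3-dioxopropan-2-yl acetate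
Product: 13 6,7-dihydroxy-2-[4-hydroxy-3-(prenyloxy)phenyl]-4-oxo-4H-chromen-3-yl acetate, via ortho-quinone 12 (not isolated)
Conditions: controlled-potential electrolysis at about +0.45 V vs Ag/AgCl (set at the foot of the catechol wave), graphite felt anode, Pt cathode, undivided cell, MeCN/0.2 M aq. NaOAc–AcOH buffer (pH 5) 1:1, rt, argon, 2.0–2.2 F/mol
Reagents that add atoms: none
Why: Proposed new method: two-electron anodic oxidation of the ring A catechol of 11, the most easily oxidized group present (the ring B phenol carries a para acyl group, and the alkene and the enol are oxidized only at far higher potential), should give ortho-quinone 12; the oxygen of the enol on C2 then adds to C8a, the beta carbon of the enone O=C7–C8=C8a and ortho to the side chain, and tautomerization restores the catechol as the 6,7-dihydroxychromone 13. The closest known reaction types are the anodic oxidation of catechols in the presence of 1,3-dicarbonyl compounds, where an enol oxygen adds to an ortho-quinone to close a benzofuran ring, and the oxidative closures of dihydrocaffeic acid to 6,7-dihydroxydihydrocoumarin and of 2-hydroxy-3',4'-dihydroxybenzophenones to 6,7-dihydroxyxanthones, where a tethered oxygen adds at the same ring position; closure of a chromone by an enol oxygen onto an acyl-quinone is not known. Ring C closes in the 6-exo-trig mode, since the attacked C8=C8a bond lies outside the new ring; the other enol oxygen could only form a four-membered ring and the central carbon cannot reach the ring. No stereocentre is formed, and the racemic C2 centre of 11 is erased by enolization. The regioselectivity needed is closure at C8a and not at C5, which would give the 7,8-dihydroxy isomer: C8a is the normal 1,4-position for oxygen nucleophiles on 4-substituted ortho-quinones, whereas C5 is alpha to the C6 carbonyl and hemmed in between that carbonyl and the side chain. The chemoselectivity needed is secured by potential control and by the acetyl group on O3, without which the hydroxy-dione would reduce 12 as a reductone; the acetate buffer supplies the general base for enolization and is too mild to harm the prenyl ether. Water that adds at C8a instead would give the 8a-hydroxy compound, which is expected to reach the same 13 by cyclodehydration, so this competing path should not cost material.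

Step 10
Reactants: 13 6,7-dihydroxy-2-[4-hydroxy-3-(prenyloxy)phenyl]-4-oxo-4H-chromen-3-yl acetate
Product: 14 3,6,7-trihydroxy-2-[4-hydroxy-3-(prenyloxy)phenyl]-4H-chromen-4-one
Conditions: NH4OAc, MeOH, rt, argon
Reagents that add atoms: none
Why: Neutral methanolysis (transesterification) of an enol acetate whose leaving group is the acidic 3-hydroxychromone. No acid reaches the prenyl ether, and no base strong enough to make the catechol air-sensitive is present.

## Compound list

1 | 3,4-dihydroxybenzaldehyde | O=Cc1ccc(O)c(O)c1 | starting material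
2 | prenyl bromide (1-bromo-3-methylbut-2-ene) | CC(C)=CCBr | starting material
3 | 4-hydroxy-3-(prenyloxy)benzaldehyde | CC(C)=CCOc1cc(C=O)ccc1O | intermediate
4 | 3-(prenyloxy)-4-(TBS-oxy)benzaldehyde | CC(C)=CCOc1cc(C=O)ccc1O[Si](C)(C)C(C)(C)C | intermediate
5 | 3-(prenyloxy)-4-(TBS-oxy)benzoic acid | CC(C)=CCOc1cc(C(=O)O)ccc1O[Si](C)(C)C(C)(C)C | intermediate
6 | 2-chloro-1-(3,4-dihydroxyphenyl)ethan-1-one | O=C(CCl)c1ccc(O)c(O)c1 | starting material
7 | 1-[3,4-bis(TBS-oxy)phenyl]-2-chloroethan-1-one | O=C(CCl)c1ccc(O[Si](C)(C)C(C)(C)C)c(O[Si](C)(C)C(C)(C)C)c1 | intermediate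
8 | 2-[3,4-bis(TBS-oxy)phenyl]-2-oxoethyl 3-(prenyloxy)-4-(TBS-oxy)benzoate | CC(C)=CCOc1cc(C(=O)OCC(=O)c2ccc(O[Si](C)(C)C(C)(C)C)c(O[Si](C)(C)C(C)(C)C)c2)ccc1O[Si](C)(C)C(C)(C)C | intermediate
9 | rac-1-[3,4-bis(TBS-oxy)phenyl]-2-hydroxy-3-[3-(prenyloxy)-4-(TBS-oxy)phenyl]propane-1,3-dione (racemic at C2) | CC(C)=CCOc1cc(C(=O)C(O)C(=O)c2ccc(O[Si](C)(C)C(C)(C)C)c(O[Si](C)(C)C(C)(C)C)c2)ccc1O[Si](C)(C)C(C)(C)C | intermediate
10 | rac-1-[3,4-bis(TBS-oxy)phenyl]-1,3-dioxo-3-[3-(prenyloxy)-4-(TBS-oxy)phenyl]propan-2-yl acetate (racemic at C2) | CC(C)=CCOc1cc(C(=O)C(OC(C)=O)C(=O)c2ccc(O[Si](C)(C)C(C)(C)C)c(O[Si](C)(C)C(C)(C)C)c2)ccc1O[Si](C)(C)C(C)(C)C | intermediate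
11 | rac-1-(3,4-dihydroxyphenyl)-3-[4-hydroxy-3-(prenyloxy)phenyl]-1,3-dioxopropan-2-yl acetate (racemic at C2) | CC(C)=CCOc1cc(C(=O)C(OC(C)=O)C(=O)c2ccc(O)c(O)c2)ccc1O | intermediate
12 | rac-1-(3,4-dioxocyclohexa-1,5-dien-1-yl)-3-[4-hydroxy-3-(prenyloxy)phenyl]-1,3-dioxopropan-2-yl acetate (ortho-quinone, racemic at C2, not isolated) | CC(C)=CCOc1cc(C(=O)C(OC(C)=O)C(=O)C2=CC(=O)C(=O)C=C2)ccc1O | intermediate
13 | 6,7-dihydroxy-2-[4-hydroxy-3-(prenyloxy)phenyl]-4-oxo-4H-chromen-3-yl acetate | CC(C)=CCOc1cc(-c2oc3cc(O)c(O)cc3c(=O)c2OC(C)=O)ccc1O | intermediate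
14 | 3,6,7-trihydroxy-2-[4-hydroxy-3-(prenyloxy)phenyl]-4H-chromen-4-one (CNP0086069.0) | CC(C)=CCOc1cc(-c2oc3cc(O)c(O)cc3c(=O)c2O)ccc1O | target

## Step count and least certain steps

Total step count: 10. Longest linear sequence: 9 steps (steps 1, 2, 3, 5, 6, 7, 8, 9, 10, from 1); the ring A branch (step 4) joins at step 5.

**Step 9 (key step, proposed new method).** The most likely failure is over-oxidation. The product catechol 13 carries the donor O1 para to its C6 hydroxyl and should be oxidized at a potential close to or below that of 11. Charge, or redox exchange with 12, can then be diverted into oxidation of the product, as happens after the cyclization of dopaquinone. Closure at the other ortho carbon (C5), which the side-chain carbonyl also activates, and intermolecular trapping of 12 by a second molecule cannot be ruled out. Limiting the charge, working dilute and a reductive work-up with ascorbic acid address the first point within the same approach.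

Fallback (known chemistry; O1 is brought in on the arene and ring C is closed at O1–C2): it sets out from acid 5 and returns at target 14. Commercial 1-(2,4,5-trihydroxyphenyl)ethan-1-one F1 would be silylated (TBSOTf, 2,6-lutidine) to 1-[2,4,5-tris(TBS-oxy)phenyl]ethan-1-one F2. Bromination at the methyl group (PhNMe3Br3, THF, 0 °C) would give 2-bromo-1-[2,4,5-tris(TBS-oxy)phenyl]ethan-1-one F3. Alkylation of the carboxylate of 5 with F3 (iPr2NEt, DMF) would give 2-oxo-2-[2,4,5-tris(TBS-oxy)phenyl]ethyl 3-(prenyloxy)-4-(TBS-oxy)benzoate F4. The acyl shift of step 6 (LiN(SiMe3)2, THF) would give rac-2-hydroxy-1-[3-(prenyloxy)-4-(TBS-oxy)phenyl]-3-[2,4,5-tris(TBS-oxy)phenyl]propane-1,3-dione F5. Et3N·3HF would free rac-2-hydroxy-1-[4-hydroxy-3-(prenyloxy)phenyl]-3-(2,4,5-trihydroxyphenyl)propane-1,3-dione F6 (not isolated). Brief warming in AcOH under argon would close ring C by addition of the ortho hydroxyl of ring A to the ring B carbonyl and loss of water, giving 14. This is the established phenacyl ester route to flavonols. Its price is a ring A building block with three oxygens and the handling of the air-sensitive F6.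

**Step 6.** The most likely failure is intermolecular acyl transfer or ester cleavage outrunning the intramolecular shift. The three-membered transition state is strained, and the ring B acyl group is deactivated by its oxygen donors. Retro-Claisen fragmentation of the product on quenching is a second risk.

Fallback: it sets out from 7 and 5 and returns at 10, by-passing 8 and 9. Displacement of the chloride of 7 by acetate (AcOH, iPr2NEt, DMF) would give 2-[3,4-bis(TBS-oxy)phenyl]-2-oxoethyl acetate F7. Treatment of 5 with 1-chloro-N,N,2-trimethylprop-1-en-1-amine would give 3-(prenyloxy)-4-(TBS-oxy)benzoyl chloride F8. C-acylation of F7 with F8 under soft enolization (MgBr2·OEt2, iPr2NEt, CH2Cl2) would give 10 directly. The C2–C3 bond is then made by an intermolecular crossed Claisen acylation of a magnesium-chelated enolate instead of by the shift.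

**Step 1.** The most likely failure is alkylation at the wrong oxygen or at both. This happens if the dianion is not fully formed, since the monoanion reacts at O4, or if the phenoxides equilibrate during the addition. Some C-alkylation is also possible.

Fallback: it sets out from 2 and returns at 3. Commercial 4-fluoro-3-hydroxybenzaldehyde F9 would be alkylated with 2 (K2CO3, DMF) to 4-fluoro-3-(prenyloxy)benzaldehyde F10, in which the only hydroxyl is the right one. Nucleophilic aromatic substitution of the fluoride, para to the aldehyde, by the alkoxide of 2-(methylsulfonyl)ethanol (NaH, DMF) would give 4-[2-(methylsulfonyl)ethoxy]-3-(prenyloxy)benzaldehyde F11 (not isolated). This loses methyl vinyl sulfone by E1cB elimination under the same conditions and gives 3. The regiochemistry is fixed by the position of the fluorine.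

**Step 8.** The most likely failure is loss or migration of the acetyl group on O3, or retro-Claisen cleavage of the dione. Fluoride is basic enough to enolize the dione, and the enolate oxygen can take over the neighbouring acetyl group. The liberated catechol is also air-sensitive.

Fallback: it sets out from 9 and returns at 14. Acylation of O3 with pivaloyl chloride (pyridine, DMAP) would give rac-1-[3,4-bis(TBS-oxy)phenyl]-1,3-dioxo-3-[3-(prenyloxy)-4-(TBS-oxy)phenyl]propan-2-yl pivalate F12, whose hindered ester should neither migrate nor be cleaved by fluoride. Desilylation as in step 8 would give rac-1-(3,4-dihydroxyphenyl)-3-[4-hydroxy-3-(prenyloxy)phenyl]-1,3-dioxopropan-2-yl pivalate F13. The anodic closure of step 9 would pass through the ortho-quinone rac-1-(3,4-dioxocyclohexa-1,5-dien-1-yl)-3-[4-hydroxy-3-(prenyloxy)phenyl]-1,3-dioxopropan-2-yl pivalate F14 (not isolated) to 6,7-dihydroxy-2-[4-hydroxy-3-(prenyloxy)phenyl]-4-oxo-4H-chromen-3-yl pivalate F15. Methanolysis (K2CO3, MeOH, 0 °C, argon) would give 14.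

## Further compounds

F1 | step 9 | 1-(2,4,5-trihydroxyphenyl)ethan-1-one | CC(=O)c1cc(O)c(O)cc1O
F2 | step 9 | 1-[2,4,5-tris(TBS-oxy)phenyl]ethan-1-one | CC(=O)c1cc(O[Si](C)(C)C(C)(C)C)c(O[Si](C)(C)C(C)(C)C)cc1O[Si](C)(C)C(C)(C)C
F3 | step 9 | 2-bromo-1-[2,4,5-tris(TBS-oxy)phenyl]ethan-1-one | O=C(CBr)c1cc(O[Si](C)(C)C(C)(C)C)c(O[Si](C)(C)C(C)(C)C)cc1O[Si](C)(C)C(C)(C)C
F4 | step 9 | 2-oxo-2-[2,4,5-tris(TBS-oxy)phenyl]ethyl 3-(prenyloxy)-4-(TBS-oxy)benzoate | CC(C)=CCOc1cc(C(=O)OCC(=O)c2cc(O[Si](C)(C)C(C)(C)C)c(O[Si](C)(C)C(C)(C)C)cc2O[Si](C)(C)C(C)(C)C)ccc1O[Si](C)(C)C(C)(C)C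
F5 | step 9 | rac-2-hydroxy-1-[3-(prenyloxy)-4-(TBS-oxy)phenyl]-3-[2,4,5-tris(TBS-oxy)phenyl]propane-1,3-dione | CC(C)=CCOc1cc(C(=O)C(O)C(=O)c2cc(O[Si](C)(C)C(C)(C)C)c(O[Si](C)(C)C(C)(C)C)cc2O[Si](C)(C)C(C)(C)C)ccc1O[Si](C)(C)C(C)(C)C
F6 | step 9 | rac-2-hydroxy-1-[4-hydroxy-3-(prenyloxy)phenyl]-3-(2,4,5-trihydroxyphenyl)propane-1,3-dione | CC(C)=CCOc1cc(C(=O)C(O)C(=O)c2cc(O)c(O)cc2O)ccc1O
F7 | step 6 | 2-[3,4-bis(TBS-oxy)phenyl]-2-oxoethyl acetate | CC(=O)OCC(=O)c1ccc(O[Si](C)(C)C(C)(C)C)c(O[Si](C)(C)C(C)(C)C)c1
F8 | step 6 | 3-(prenyloxy)-4-(TBS-oxy)benzoyl chloride | CC(C)=CCOc1cc(C(Cl)=O)ccc1O[Si](C)(C)C(C)(C)C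
F9 | step 1 | 4-fluoro-3-hydroxybenzaldehyde | O=Cc1ccc(F)c(O)c1
F10 | step 1 | 4-fluoro-3-(prenyloxy)benzaldehyde | CC(C)=CCOc1cc(C=O)ccc1F
F11 | step 1 | 4-[2-(methylsulfonyl)ethoxy]-3-(prenyloxy)benzaldehyde | CC(C)=CCOc1cc(C=O)ccc1OCCS(C)(=O)=O
F12 | step 8 | rac-1-[3,4-bis(TBS-oxy)phenyl]-1,3-dioxo-3-[3-(prenyloxy)-4-(TBS-oxy)phenyl]propan-2-yl pivalate | CC(C)=CCOc1cc(C(=O)C(OC(=O)C(C)(C)C)C(=O)c2ccc(O[Si](C)(C)C(C)(C)C)c(O[Si](C)(C)C(C)(C)C)c2)ccc1O[Si](C)(C)C(C)(C)C
F13 | step 8 | rac-1-(3,4-dihydroxyphenyl)-3-[4-hydroxy-3-(prenyloxy)phenyl]-1,3-dioxopropan-2-yl pivalate | CC(C)=CCOc1cc(C(=O)C(OC(=O)C(C)(C)C)C(=O)c2ccc(O)c(O)c2)ccc1O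
F14 | step 8 | rac-1-(3,4-dioxocyclohexa-1,5-dien-1-yl)-3-[4-hydroxy-3-(prenyloxy)phenyl]-1,3-dioxopropan-2-yl pivalate | CC(C)=CCOc1cc(C(=O)C(OC(=O)C(C)(C)C)C(=O)C2=CC(=O)C(=O)C=C2)ccc1O
F15 | step 8 | 6,7-dihydroxy-2-[4-hydroxy-3-(prenyloxy)phenyl]-4-oxo-4H-chromen-3-yl pivalate | CC(C)=CCOc1cc(-c2oc3cc(O)c(O)cc3c(=O)c2OC(=O)C(C)(C)C)ccc1O
A1 | alternative 1 | (E)-1-[2-hydroxy-4,5-bis(methoxymethoxy)phenyl]-3-[4-(methoxymethoxy)-3-(prenyloxy)phenyl]prop-2-en-1-one | CC(C)=CCOc1cc(/C=C/C(=O)c2cc(OCOC)c(OCOC)cc2O)ccc1OCOC
A2 | alternative 1 | 3-hydroxy-6,7-bis(methoxymethoxy)-2-[4-(methoxymethoxy)-3-(prenyloxy)phenyl]-4H-chromen-4-one | CC(C)=CCOc1cc(-c2oc3cc(OCOC)c(OCOC)cc3c(=O)c2O)ccc1OCOC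
A3 | alternative 2 | 4-oxo-2-[3-(prenyloxy)-4-(TBS-oxy)phenyl]-4H-pyran-3-yl acetate | CC(C)=CCOc1cc(-c2occc(=O)c2OC(C)=O)ccc1O[Si](C)(C)C(C)(C)C
A4 | alternative 2 | 2,3-bis(trimethylsilyloxy)buta-1,3-diene | C=C(O[Si](C)(C)C)C(=C)O[Si](C)(C)C
A5 | alternative 2 | rac-cis-4-oxo-2-[3-(prenyloxy)-4-(TBS-oxy)phenyl]-6,7-bis(trimethylsilyloxy)-4a,5,8,8a-tetrahydro-4H-chromen-3-yl acetate (cis ring fusion, racemic; one enantiomer drawn) | CC(C)=CCOc1cc(C2=C(OC(C)=O)C(=O)[C@@H]3CC(O[Si](C)(C)C)=C(O[Si](C)(C)C)C[C@@H]3O2)ccc1O[Si](C)(C)C(C)(C)C
A6 | alternative 3 | 1-[2-hydroxy-4,5-bis(TBS-oxy)phenyl]-3-[3-(prenyloxy)-4-(TBS-oxy)phenyl]prop-2-yn-1-one | CC(C)=CCOc1cc(C#CC(=O)c2cc(O[Si](C)(C)C(C)(C)C)c(O[Si](C)(C)C(C)(C)C)cc2O)ccc1O[Si](C)(C)C(C)(C)C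
A7 | alternative 3 | 6,7-bis(TBS-oxy)-2-[3-(prenyloxy)-4-(TBS-oxy)phenyl]-4H-chromen-4-one | CC(C)=CCOc1cc(-c2cc(=O)c3cc(O[Si](C)(C)C(C)(C)C)c(O[Si](C)(C)C(C)(C)C)cc3o2)ccc1O[Si](C)(C)C(C)(C)C
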